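The earlier runs and the new flask stem from a simulated flask for substances that don't exist; the scatter is artificial.

The trap with this flask is to set it halfway between beta and epsilon, since its partner charge lies between theirs.

common to all: substrate 0.098 M (fed, over 6.0 h); free catalyst 0.1 mol%
- beta: partner 0.67 equiv; run made earlier
- epsilon: partner 1.5 equiv; run made earlier
- flask: partner 1.00 equiv; time 40 h

| run | time / h | substrate / % | product / % |
|---|---|---|---|
| beta | 2.50 | 39.9 | 1.3 |
| beta | 4.00 | 62.9 | 3.7 |
| beta | 6.00 | 92.5 | 7.1 |
| beta | 10.0 | 85.7 | 14.0 |
| beta | 15.0 | 77.9 | 22.3 |
| beta | 20.0 | 70.1 | 29.6 |
| beta | 30.0 | 58.9 | 40.7 |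
| epsilon | 1.50 | 24.6 | 0.4 |
| epsilon | 5.00 | 77.2 | 6.3 |
| epsilon | 10.0 | 82.0 | 17.9 |
| epsilon | 15.0 | 71.5 | 28.3 |
| epsilon | 20.0 | 61.6 | 38.4 |
| epsilon | 25.0 | 54.2 | 46.1 |
| epsilon | 30.0 | 46.7 | 53.2 |

(standard deviation of a reading: 0.3 percentage points)

- the state of affairs at 40 h: stopped, and by what, or still going (all of the substrate has reacted / the partner has run out first / no working catalyst is left / it is still moving)
- part of the substrate gone at 40 h
- the product standing at 40 h, as a percentage of the substrate charged

- the numbers in the tables scatter by 0.3 percentage points (one standard deviation)
- candidate steps: partner + free catalyst -> catalyst intermediate A; substrate + catalyst intermediate A -> catalyst intermediate B; catalyst intermediate A -> spent catalyst; catalyst intermediate B -> free catalyst + product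
- percentages count the whole charge, also what has not yet gone in
- the reaction counts as stopped when no species that holds the substrate changes by six tenths of a point or more over the second half of the time

I treated catalyst intermediate B as passing on at once, so each turn of the catalyst costs a wait for partner plus a wait for substrate. Then [substrate]/rate is a straight line in [substrate]/[partner]. Once the feed has ended the flask keeps that ratio near 1, so from 6.0 h on its substrate should fall exponentially. Over their last readings, beta's substrate took 57.4 h to fall by a factor e and epsilon's took 36.1 h, so beta ran slower. Starting from beta's 92.5% at 6.00 h, those two times bracket the flask's product between 48.8% and 63.9%.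

The ratio was near 2 in beta and near 0.5 in epsilon, so the flask lies a third of the way from epsilon, not halfway. That gives 43.2 h, the e-fold time at equal [substrate] and [partner], a pseudo-first-order time constant. I therefore reckoned 57.9% product, with 25 percentage points of substrate lost between half time and the end, so still moving.

The forecast said it is still moving, with 56.5% gone (53% to 60%) and 56.4% product, holding that “the first two steps share rate control”. That stands inside my bracket, a little below my figure.

The flask gave 59.4% product, and it is still moving.

    partner + free catalyst → catalyst intermediate A (k = 778 M⁻¹ h⁻¹)
    substrate + catalyst intermediate A → catalyst intermediate B (k = 462 M⁻¹ h⁻¹)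
    catalyst intermediate A → spent catalyst (k = 0.00395 h⁻¹)
    catalyst intermediate B → free catalyst + product (k = 149 h⁻¹)

Substrate and partner each stood at 40.6% in the flask. Applied to the flask's 91.8% at the end of the feed, 43.2 h leaves 41.8%. A further flask, like this one but with 0.04 mol% of free catalyst, reached 29.6% conversion. Stretching 43.2 h by the loading ratio gives 108 h. With beta's product at 6.00 h cut in the same proportion, that leaves 70.8% of the substrate at 40.0 h, and that further flask held 70.4%.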